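**Plan**

- Enabling feature: in the target benzene ring, C1 (CO2H) and C6 (10-phenyldecyl) are neighbours that can come from the two sp carbons of a 2-alkynoate, and C2(–O)–C3–C4–C5 is a four-carbon unit oxygenated at one end, i.e. a 1-alkoxy-1,3-diene.
- Retrosynthesis: OH and CO2H are traced back to OMe and CO2Me. The arene is then cut at C1–C2 and C5–C6 (C2 and C5 re-bridged by C2H4) to methyl 13-phenyltridec-2-ynoate and 1-methoxycyclohexa-1,3-diene. The alkynoate is cut at the ester carbon–alkyne bond, the propargylic C3–C4 bond and the phenyl–CH2 bond.
- Forward: the chain is joined linearly (Ph–C10 by copper-catalysed Grignard coupling, C10–C≡CH by acetylide SN2, C≡C–CO2Me by acylation). The only new ring, the benzene, then arises by [4+2]/retro-[4+2], and both O-methyl groups are removed last.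
- Stereochemistry: there is none to set. The target has no stereocentre and no stereogenic double bond, and the bridgehead centres of the transient bicyclic adduct disappear on aromatisation.

Key step: step 4

Remark on the chemistry: the target SMILES carries no stereodescriptor and the molecule is achiral, so "single enantiomer" is taken to mean the single constitution drawn.

**Route**

Step 1
Reactants: 1 phenylmagnesium bromide (commercial solution in THF); 2 1,10-dibromodecane (3 equiv)
Product: 3 (10-bromodecyl)benzene
Conditions: Li2CuCl4 (3 mol %), THF/NMP, slow addition of 1 at 0 °C, then rt; excess 2 removed by vacuum distillation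
Reagents that add atoms: none
Why: Kochi-type copper-catalysed cross-coupling of a Grignard reagent with an unhindered primary alkyl bromide, in which the threefold excess of the symmetrical dibromide and the slow addition of 1 should hold the reaction at monosubstitution.

Step 2
Reactants: 3 (10-bromodecyl)benzene
Product: 4 12-phenyldodec-1-yne
Conditions: HC≡CLi·H2NCH2CH2NH2 (1.5 equiv), DMSO, 10 °C → rt
Reagents that add atoms: lithium acetylide–ethylenediamine complex, [Li]C#C.NCCN
Why: SN2 alkylation of an acetylide by a primary bromide in a dipolar aprotic solvent, the classical terminal-alkyne synthesis, for which the unbranched electrophile leaves little room for E2 elimination.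

Step 3
Reactants: 4 12-phenyldodec-1-yne
Product: 6 methyl 13-phenyltridec-2-ynoate, via (12-phenyldodec-1-yn-1-yl)lithium 5 (not isolated)
Conditions: n-BuLi (1.05 equiv), THF, −78 °C; then ClCO2Me (1.5 equiv), −78 → 0 °C
Reagents that add atoms: methyl chloroformate, COC(=O)Cl
Why: Selective deprotonation of the terminal alkyne C–H (far more acidic than the benzylic C–H) followed by C-acylation of the acetylide with a chloroformate is the standard preparation of 2-alkynoates, and the excess electrophile at low temperature should prevent a second addition to the ester.

Step 4
Reactants: 6 methyl 13-phenyltridec-2-ynoate; 7 1-methoxycyclohexa-1,3-diene (4 equiv, calculated on the 1,3-diene content of the commercial material)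
Product: 9 methyl 2-methoxy-6-(10-phenyldecyl)benzoate, via bicyclo[2.2.2]octadiene adduct 8 (not isolated)
Conditions: neat, BHT (cat.), base-washed sealed tube, Ar, 185 °C; volatiles then stripped under vacuum
Reagents that add atoms: none
Why: The electron-rich 1-methoxydiene 7 and the electron-poor alkynoate 6 combine in a concerted, thermally allowed normal-demand [4+2] cycloaddition to the 1-methoxybicyclo[2.2.2]octa-2,5-diene 8, which at the same temperature undergoes retro-[4+2] extrusion of its CH2–CH2 bridge as ethylene, the gain of aromaticity and the escape of the gas making the sequence irreversible. The closest known reaction type is the Alder–Rickert synthesis of 2-alkoxybenzoates from 1-alkoxycyclohexa-1,3-dienes and acetylenic esters, in which 3-alkyl alkynoates react only near 180–200 °C, hence the neat mixture, the excess of 7 and the inhibitor. The one ring formed, the benzene ring of the salicylate, closes by intermolecular suprafacial cycloaddition that makes arene bonds C1–C2 and C5–C6 together, and the departure of ethylene then leaves the arene at the correct oxidation level without a dehydrogenation step. No stereocentre is created in 9, because the two bridgehead centres of racemic 8 are flattened on aromatisation. The selectivity needed is regiochemical (methoxy ortho to the ester) and is secured by frontier-orbital polarisation: the methoxy group enlarges the HOMO coefficient at the distal diene terminus C4, the ester enlarges the LUMO coefficient at the alkyl-bearing alkyne carbon, and union of these two atoms forces C1(OMe) onto the ester-bearing carbon. Neither the decamethylene tether nor the terminal phenyl group offers a reactive site under these conditions.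

Step 5
Reactants: 9 methyl 2-methoxy-6-(10-phenyldecyl)benzoate
Product: 12 2-hydroxy-6-(10-phenyldecyl)benzoic acid, via sodium 2-methoxy-6-(10-phenyldecyl)benzoate 10 (not isolated), via disodium 2-oxido-6-(10-phenyldecyl)benzoate 11 (not isolated)
Conditions: NaSEt (6 equiv), DMF, 130 °C, Ar; then 1 M HCl, 0 °C
Reagents that add atoms: none
Why: The soft thiolate attacks the two O-methyl carbons by SN2 (BAl2 cleavage of the methyl ester first, then thiolate cleavage of the aryl methyl ether), which bypasses the carbonyl of the 2,6-disubstituted benzoate that resists ordinary saponification, and cold acidification should liberate the salicylic acid without decarboxylation.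

**Compound list**

1 | phenylmagnesium bromide | Br[Mg]c1ccccc1 | starting material
2 | 1,10-dibromodecane | BrCCCCCCCCCCBr | starting material
3 | (10-bromodecyl)benzene | BrCCCCCCCCCCc1ccccc1 | intermediate
4 | 12-phenyldodec-1-yne | C#CCCCCCCCCCCc1ccccc1 | intermediate
5 | (12-phenyldodec-1-yn-1-yl)lithium (not isolated) | [Li]C#CCCCCCCCCCCc1ccccc1 | intermediate
6 | methyl 13-phenyltridec-2-ynoate | COC(=O)C#CCCCCCCCCCCc1ccccc1 | intermediate
7 | 1-methoxycyclohexa-1,3-diene | COC1=CC=CCC1 | starting material
8 | methyl 1-methoxy-3-(10-phenyldecyl)bicyclo[2.2.2]octa-2,5-diene-2-carboxylate (racemic, not isolated) | COC12CCC(C=C1)C(CCCCCCCCCCc3ccccc3)=C2C(=O)OC | intermediate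
9 | methyl 2-methoxy-6-(10-phenyldecyl)benzoate | COC(=O)c1c(OC)cccc1CCCCCCCCCCc1ccccc1 | intermediate
10 | sodium 2-methoxy-6-(10-phenyldecyl)benzoate (not isolated) | [Na+].[O-]C(=O)c1c(OC)cccc1CCCCCCCCCCc1ccccc1 | intermediate
11 | disodium 2-oxido-6-(10-phenyldecyl)benzoate (not isolated) | [Na+].[Na+].[O-]C(=O)c1c([O-])cccc1CCCCCCCCCCc1ccccc1 | intermediate
12 | 2-hydroxy-6-(10-phenyldecyl)benzoic acid (achiral) | O=C(O)c1c(O)cccc1CCCCCCCCCCc1ccccc1 | target

**Totals**

Total step count: 5. Longest linear sequence: 5 steps (1 and 2 to 12); diene 7 is bought.

**Steps most likely to fail**

Step 4. The bimolecular cycloaddition of the 3-alkyl alkynoate may be slower than thermal consumption of the diene. The diene can disproportionate to anisole, polymerise, or undergo a 1,5-hydrogen shift to the 2-methoxy isomer, which would lead to the 4-methoxy regioisomer. The result would be stalled conversion or regiochemical leakage. The fallback raises the dienophile reactivity by moving to the aldehyde oxidation level, so that the diene-consuming step runs at low temperature. It sets out from alkyne 4. Lithiation (n-BuLi, THF, −78 °C), formylation with DMF and inverse quench into aqueous KH2PO4 should give 13-phenyltridec-2-ynal F1. Heating F1 with 7 in toluene at about 100 °C should give the bridged adduct 1-methoxy-3-(10-phenyldecyl)bicyclo[2.2.2]octa-2,5-diene-2-carbaldehyde F2. After removal of excess diene, F2 is heated to about 170 °C in o-xylene to expel ethylene and give 2-methoxy-6-(10-phenyldecyl)benzaldehyde F3. Pinnick oxidation (NaClO2, NaH2PO4, 2-methyl-2-butene, t-BuOH/H2O) then gives 2-methoxy-6-(10-phenyldecyl)benzoic acid F4. Under the conditions of step 5, F4 is deprotonated by the thiolate and comes back to the route at 10.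

Step 5. The second demethylation may stall, because the aryl methyl ether of carboxylate 10 is electron-rich and sits next to an anionic group. Prolonged heating also risks decarboxylation during work-up. The fallback replaces nucleophilic demethylation by Lewis-acid ether cleavage followed by acyl–oxygen hydrolysis. It sets out from 9. BBr3 (CH2Cl2, −78 → 0 °C), assisted by chelation to the neighbouring ester carbonyl, should give methyl 2-hydroxy-6-(10-phenyldecyl)benzoate F5. Hydrolysis with KOH in DMSO/H2O at 80 °C and cold acidification then lead to 12.

Step 1. Coupling at both bromides (giving 1,10-diphenyldecane) and incomplete separation of the monobromide from excess dibromide could make clean 3 hard to obtain. The fallback differentiates the two chain ends from the outset. It sets out from 1 (2.2 equiv) and commercial 10-bromodecan-1-ol (OCCCCCCCCCCBr). With Li2CuCl4 (cat.) in THF at 0 °C → rt, the first equivalent of 1 deprotonates the hydroxyl and the second couples at the bromide, to give 10-phenyldecan-1-ol F6. An Appel reaction (CBr4, PPh3, CH2Cl2, 0 °C) converts F6 into 3, where the route is rejoined.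

**Further compounds**

F1 | step 4 | 13-phenyltridec-2-ynal | O=CC#CCCCCCCCCCCc1ccccc1
F2 | step 4 | 1-methoxy-3-(10-phenyldecyl)bicyclo[2.2.2]octa-2,5-diene-2-carbaldehyde (racemic) | COC12CCC(C=C1)C(CCCCCCCCCCc3ccccc3)=C2C=O
F3 | step 4 | 2-methoxy-6-(10-phenyldecyl)benzaldehyde | COc1cccc(CCCCCCCCCCc2ccccc2)c1C=O
F4 | step 4 | 2-methoxy-6-(10-phenyldecyl)benzoic acid | COc1cccc(CCCCCCCCCCc2ccccc2)c1C(=O)O
F5 | step 5 | methyl 2-hydroxy-6-(10-phenyldecyl)benzoate | COC(=O)c1c(O)cccc1CCCCCCCCCCc1ccccc1
F6 | step 1 | 10-phenyldecan-1-ol | OCCCCCCCCCCc1ccccc1
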